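All runs were computed from invented constants; scatter was added.

| flask | L | Z | J | D | remark | time |
|---|---|---|---|---|---|---|
| south-east | 23 mM | 23 mM | 0.60 equiv | 0.2 mol% | run made earlier |  |
| west | 52 mM | 52 mM | 0.60 equiv | 0.2 mol% | run made earlier |  |
| flask | 35 mM | 35 mM | 0.600 equiv | 0.2 mol% |  | 40 min |

| run | time / min | E / % | X / % |
|---|---|---|---|
| south-east | 4.00 | 0.4 | 0 |
| south-east | 8.00 | 1.8 | 1.2 |
| south-east | 20.0 | 6.6 | 3.9 |
| south-east | 50.0 | 13.0 | 11.0 |
| west | 12.0 | 3.6 | 1.7 |
| west | 25.0 | 9.2 | 6.7 |
| west | 40.0 | 13.5 | 10.9 |
| west | 50.0 | 15.3 | 13.1 |

(each reading ± 0.5 percentage points)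

- D is single-handed; L and Z are mirror images of each other, charged as a racemate, each of them at the stated concentration
- given per volume of solution although it is solid: J
- at the start none of J is in solution
- an excess is the difference of the two amounts in percent of their sum
- an excess is below zero if the other one leads

- excess of E over X in the product at 50 s
- excess of E over X in the product at 40 min
- part of the L and Z charged together that has reacted at 40 min

The slowness struck me first: late in both runs, E and X together grew by a mere 0.00475 min⁻¹ of the charge, but the gap E−X stood level, at a mean reading of 0.0227 of the charge. I therefore supposed that new product keeps arriving with a fixed preference (kinetic control) and that the gap fades with a memory time τ, so that gap = birth excess × rate × τ. The west reading at 12.0 min, taken as an exponential rise towards that level, gave τ = 6.59 min, and hence the birth excess, the excess of E over X among product just made, came to 72.4%, a rough reading given the scatter of 0.5 percentage points. Because 50 s is shorter than τ, I expected ea near that figure. By 40 min, with conversion interpolated to 0.220, I reckoned eb as 10.3%.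

The forecast gave 36%, 10.5% and 22%, on the view that “an early selective channel dies, or saturates”.

The flask gave 69.5%, 7.24% and 25.2%.

    Q + D + Z → D + X (k = 6800 L² mol⁻² min⁻¹)
    Q + D + L → D + E (k = 44000 L² mol⁻² min⁻¹)
    E ⇌ X (k = 0.0950 min⁻¹)
    J ⇌ Q, rate k4*(cs4 - [Q]) while solid is left; crystals form when [Q] > cs4 (solubility = 16.0 mM, k = 0.0550 min⁻¹)

The flask's excess at 50 s lay 3 points below the birth excess, but its preference did not stay fixed: it used Q 5.7 times as fast on L as on Z at 15.0 min and 4.1 times as fast at 40.0 min, when less of its L remained than of its Z, at 58% against 92%. Yet E stood at 13.5% and X at 11.7%, with 7.61% of the charge having passed net from E to X.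

For a neighbour flask with 0.360 equiv of J, the birth excess again gives 72.4% as the excess at 50 s; that neighbour gave 69.5%.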